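Atoms are numbered from the lactone carbonyl C1 to the aldehyde carbon C24. Retrosynthetically the C17 ketone and C24 aldehyde go back to alcohols, and the C13–C14 diene bond is cut (Stille) into a C1–C13 alkenyl iodide and a C14–C24 alkenylstannane.
East half: C14–Sn (hydrostannation), C16–C17 (allenylzinc addition), then the ring bond O–C22. C22 is the fully substituted ether carbon of the oxolane (O, C19, C20, C21, C22) and its CH2CHO arm C23–C24 can be carried as vinyl, so C22 is the branched end of an allyl unit C22–C23–C24 that the C19 oxygen reaches by 5-exo attack.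
Further East cuts: C22–CH3 and C23–C24 (methylalumination/formaldehyde on an alkyne), C18–C19 (crotylboration). West half: C2=C3 and O–C1 (acrylate ring-closing metathesis), C4–C5 (crotylboration), C6=C7 (Wittig), C8=C9 (Still–Gennari).
Forward: one Evans alkylation gives (2R)-2-methylpent-4-yn-1-ol, the source of both C10 and C20. The oxolane is closed first (step 9), the lactone second (step 25), the halves are joined at C13–C14 (step 26) and the two carbinols are oxidised last (step 27).
Stereochemistry: C10 and C20 from the oxazolidinone auxiliary; C18/C19 and C4/C5 from (E)-crotyl-B(Ipc)2; C22 from the chiral diphosphine on palladium; C16 from (S)-pent-3-yn-2-yl mesylate; 8Z from Still–Gennari, 6E from the Wittig step, 12E, 14E and the E allyl carbonate from syn additions to alkynes.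

Key step: step 9

Remark: (2S)-pent-3-yn-2-ol (16) is assumed to be purchasable in high enantiomeric purity; the C17 carbinol configuration formed in step 13 is immaterial because C17 becomes the ketone.

**Shared building block**

Step 1
Reactants: 1 (4S)-4-benzyl-3-propanoyl-1,3-oxazolidin-2-one; 2 3-bromoprop-1-yne
Product: 3 (4S)-4-benzyl-3-[(2R)-2-methylpent-4-ynoyl]-1,3-oxazolidin-2-one
Conditions: NaN(SiMe3)2, THF, −78 °C; then 2, −78 → −30 °C
Reagents that add atoms: none
Why: Evans alkylation: the chelated Z sodium enolate is alkylated by the propargylic bromide on the face opposite the benzyl group, which sets the (R)-methyl centre that later serves as both C10 and C20.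

Step 2
Reactants: 3 (4S)-4-benzyl-3-[(2R)-2-methylpent-4-ynoyl]-1,3-oxazolidin-2-one
Product: 4 (2R)-2-methylpent-4-yn-1-ol
Conditions: LiBH4, MeOH, THF, 0 °C
Reagents that add atoms: none
Why: Hydride cleavage of the N-acyloxazolidinone (LiBH4 reduction) releases the primary alcohol and the recoverable auxiliary without touching the α-centre or the alkyne.

**East half (C14–C24)**

Step 3
Reactants: 4 (2R)-2-methylpent-4-yn-1-ol
Product: 5 (2R)-2-methylpent-4-ynal
Conditions: Dess–Martin periodinane, CH2Cl2, 0 °C → rt; used directly as a solution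
Reagents that add atoms: none
Why: Dess–Martin oxidation stops at the aldehyde under near-neutral conditions that should not epimerise the α-methyl centre; the volatile aldehyde is not concentrated to dryness.

Step 4
Reactants: 5 (2R)-2-methylpent-4-ynal
Product: 6 (3S,4R,5R)-3,5-dimethyloct-1-en-7-yn-4-ol
Conditions: trans-but-2-ene, KOt-Bu, n-BuLi, THF, −78 → −45 °C; (−)-Ipc2BOMe, −78 °C; BF3·OEt2; 5, −78 °C; then NaOH, H2O2
Reagents that add atoms: trans-but-2-ene, C/C=C/C
Why: Brown crotylboration: the (E)-crotylborane adds through a chair transition state that gives the anti C18/C19 pair, and the isopinocampheyl groups from (+)-α-pinene direct attack to the si face of the aldehyde, the same sense as the anti-Felkin preference of E-crotylboron reagents for α-methyl aldehydes, so C18 and C19 are set anti,anti to C20.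

Step 5
Reactants: 6 (3S,4R,5R)-3,5-dimethyloct-1-en-7-yn-4-ol
Product: 8 (2S,3R,4R)-2,4-dimethylhept-6-yne-1,3-diol, via ozonide 7 (not isolated)
Conditions: O3, CH2Cl2, −78 °C (Sudan Red 7B end point); then NaBH4, MeOH, −78 °C → rt
Reagents that add atoms: ozone, [O-][O+]=O
Why: Ozonolysis of the terminal alkene, which reacts far faster than the alkyne, with NaBH4 reduction of the ozonide converts the vinyl group into the C17 hydroxymethyl group.

Step 6
Reactants: 8 (2S,3R,4R)-2,4-dimethylhept-6-yne-1,3-diol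
Product: 9 (2S,3R,4R)-1-{[tert-butyl(dimethyl)silyl]oxy}-2,4-dimethylhept-6-yn-3-ol
Conditions: TBSCl, imidazole, CH2Cl2, −20 → 0 °C
Reagents that add atoms: tert-butyl(chloro)dimethylsilane, CC(C)(C)[Si](C)(C)Cl
Why: Silyl ether formation is selective for the primary hydroxyl, the C19 hydroxyl being flanked by two methyl-bearing carbons.

Step 7
Reactants: 9 (2S,3R,4R)-1-{[tert-butyl(dimethyl)silyl]oxy}-2,4-dimethylhept-6-yn-3-ol
Product: 11 (2E,5R,6R,7S)-8-{[tert-butyl(dimethyl)silyl]oxy}-3,5,7-trimethyloct-2-ene-1,6-diol, via alkenylalane 10 (not isolated)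
Conditions: Me3Al, Cp2ZrCl2 (25 mol %), CH2Cl2, 0 °C → rt; then n-BuLi, THF/hexane, 0 °C; (CH2O)n, rt
Reagents that add atoms: trimethylaluminium, C[Al](C)C; paraformaldehyde (as formaldehyde), C=O
Why: Negishi zirconium-catalysed methylalumination adds methyl and aluminium syn across the terminal alkyne (methyl to C22, aluminium to C23) and the derived alanate is hydroxymethylated by formaldehyde with retention, which gives the E trisubstituted allylic alcohol as a single geometric isomer while the C19 hydroxyl is masked as its aluminium alkoxide.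

Step 8
Reactants: 11 (2E,5R,6R,7S)-8-{[tert-butyl(dimethyl)silyl]oxy}-3,5,7-trimethyloct-2-ene-1,6-diol
Product: 12 (2E,5R,6R,7S)-8-{[tert-butyl(dimethyl)silyl]oxy}-6-hydroxy-3,5,7-trimethyloct-2-en-1-yl methyl carbonate
Conditions: ClCO2Me, pyridine, CH2Cl2, −20 → 0 °C
Reagents that add atoms: methyl chloroformate, COC(=O)Cl
Why: Acylation with methyl chloroformate and pyridine is selective for the unhindered primary allylic hydroxyl and installs the leaving group, leaving the C19 hydroxyl free as the internal nucleophile.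

Step 9
Reactants: 12 (2E,5R,6R,7S)-8-{[tert-butyl(dimethyl)silyl]oxy}-6-hydroxy-3,5,7-trimethyloct-2-en-1-yl methyl carbonate
Product: 13 tert-butyl{(2S)-2-[(2R,3R,5R)-5-ethenyl-3,5-dimethyloxolan-2-yl]propoxy}dimethylsilane
Conditions: Pd2(dba)3·CHCl3 (2.5 mol %), (1R,2R)-N,N′-bis[2-(diphenylphosphanyl)benzoyl]cyclohexane-1,2-diamine (7.5 mol %), degassed CH2Cl2, rt
Reagents that add atoms: none
Why: Zerovalent palladium ionises the allylic carbonate with loss of CO2 and methoxide to a π-allyl complex over C22–C24, the methoxide deprotonates the C19 hydroxyl, and the alkoxide attacks C22 on the face away from palladium, which forms the O–C22 bond and leaves C23=C24 as vinyl. The closest known reaction is the Tsuji–Trost asymmetric allylic etherification in its intramolecular form, established for hydroxy- and hydroxyaryl-substituted allylic carbonates that close to 2-vinyl cyclic ethers with fully substituted carbons. The oxolane (O, C19, C20, C21, C22) closes in a 5-exo mode at the branched allyl terminus, since attack at C24 would require a seven-membered ring. The new C22 centre is set by the chiral diphosphine: the two faces of the allyl unit exchange through the C24 σ-bound form faster than ring closure, and the ligand pocket selects the diastereomeric complex whose closure gives (22R), with the vinyl group trans to the C19 side chain. The step needs face selection at C22 and a single allyl geometry; the E carbonate from the syn methylalumination (C21 syn, methyl anti on the allyl) secures the second, and the pseudo-equatorial C19 and C20 substituents of the closing envelope assist the first. The (R,R) ligand is the committed choice, and whether it is the matched antipode for this substrate is the principal uncertainty of the route.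

Step 10
Reactants: 13 tert-butyl{(2S)-2-[(2R,3R,5R)-5-ethenyl-3,5-dimethyloxolan-2-yl]propoxy}dimethylsilane
Product: 14 (2S)-2-[(2R,3R,5R)-5-ethenyl-3,5-dimethyloxolan-2-yl]propan-1-ol
Conditions: Bu4NF, THF, 0 °C → rt
Reagents that add atoms: none
Why: Fluoride-mediated cleavage of the primary silyl ether frees the C17 alcohol; the ether and vinyl groups are inert.

Step 11
Reactants: 14 (2S)-2-[(2R,3R,5R)-5-ethenyl-3,5-dimethyloxolan-2-yl]propan-1-ol
Product: 15 (2R)-2-[(2R,3R,5R)-5-ethenyl-3,5-dimethyloxolan-2-yl]propanal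
Conditions: Dess–Martin periodinane, CH2Cl2, 0 °C; used crude
Reagents that add atoms: none
Why: Dess–Martin oxidation gives the α-methyl aldehyde, which is used without purification so that C18 is not exposed to epimerising conditions.

Step 12
Reactants: 16 (2S)-pent-3-yn-2-ol
Product: 17 (2S)-pent-3-yn-2-yl methanesulfonate
Conditions: MsCl, Et3N, CH2Cl2, −78 °C
Reagents that add atoms: methanesulfonyl chloride, CS(=O)(=O)Cl
Why: Sulfonylation at oxygen (mesylate formation) activates the propargylic alcohol without touching its stereocentre.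

Step 13
Reactants: 15 (2R)-2-[(2R,3R,5R)-5-ethenyl-3,5-dimethyloxolan-2-yl]propanal; 17 (2S)-pent-3-yn-2-yl methanesulfonate
Product: 19 (2S,3R,4R)-2-[(2R,3R,5R)-5-ethenyl-3,5-dimethyloxolan-2-yl]-4-methylhept-5-yn-3-ol, via allenylzinc 18 (not isolated)
Conditions: Pd(OAc)2 (5 mol %), PPh3 (5 mol %), Et2Zn (3 equiv), THF, −78 → −20 °C
Reagents that add atoms: none
Why: Marshall propargylation: zerovalent palladium displaces the mesylate in an anti SN2′ sense, transmetalation with Et2Zn gives the allenylzinc with retention, and its SE2′ addition to the aldehyde through a cyclic transition state transfers the axial chirality to C16 (R) and places the C17 hydroxyl anti.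

Step 14
Reactants: 19 (2S,3R,4R)-2-[(2R,3R,5R)-5-ethenyl-3,5-dimethyloxolan-2-yl]-4-methylhept-5-yn-3-ol
Product: 20 (2S,3R,4R,5E)-2-[(2R,3R,5R)-5-ethenyl-3,5-dimethyloxolan-2-yl]-4-methyl-6-(tributylstannyl)hept-5-en-3-ol
Conditions: Bu3SnH, PdCl2(PPh3)2 (3 mol %), THF, 0 °C → rt
Reagents that add atoms: tributylstannane, CCCC[SnH](CCCC)CCCC
Why: Palladium-catalysed hydrostannation adds H and SnBu3 syn across the alkyne with tin at the less hindered, methyl-bearing C14 remote from the branched C16, which gives the E alkenylstannane; alkenes and the free hydroxyl are not affected.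

Step 15
Reactants: 20 (2S,3R,4R,5E)-2-[(2R,3R,5R)-5-ethenyl-3,5-dimethyloxolan-2-yl]-4-methyl-6-(tributylstannyl)hept-5-en-3-ol
Product: 22 (2S,3R,4R,5E)-2-[(2R,3R,5R)-5-(2-hydroxyethyl)-3,5-dimethyloxolan-2-yl]-4-methyl-6-(tributylstannyl)hept-5-en-3-ol, via alkylborane 21 (not isolated)
Conditions: 9-BBN (3 equiv), THF, 0 °C → rt; then aq NaOH, H2O2, 0 °C
Reagents that add atoms: hydrogen peroxide, OO
Why: Hydroboration–oxidation: 9-BBN adds anti-Markovnikov to the monosubstituted vinyl group far faster than to the trisubstituted, tin-bearing alkene, and alkaline peroxide replaces boron by hydroxyl without cleaving the carbon–tin bond.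

**West half (C1–C13)**

Step 16
Reactants: 4 (2R)-2-methylpent-4-yn-1-ol
Product: 24 (2R,4E)-5-iodo-2-methylpent-4-en-1-ol, via alkenylzirconocene 23 (not isolated)
Conditions: Cp2Zr(H)Cl (2.5 equiv), THF, rt; then I2, 0 °C
Reagents that add atoms: iodine, II
Why: Hydrozirconation–iodination: after the first equivalent of Cp2Zr(H)Cl is consumed by the hydroxyl, syn addition to the terminal alkyne places zirconium at C13 and iodinolysis with retention gives the E alkenyl iodide.

Step 17
Reactants: 24 (2R,4E)-5-iodo-2-methylpent-4-en-1-ol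
Product: 25 (2R,4E)-5-iodo-2-methylpent-4-enal
Conditions: Dess–Martin periodinane, CH2Cl2, 0 °C → rt; used directly
Reagents that add atoms: none
Why: Dess–Martin oxidation to the α-methyl aldehyde without epimerisation; the alkenyl iodide is inert.

Step 18
Reactants: 26 methyl 2-[bis(2,2,2-trifluoroethoxy)phosphoryl]acetate
Product: 27 methyl 2-[bis(2,2,2-trifluoroethoxy)phosphoryl]butanoate
Conditions: KOt-Bu, EtI, THF, 0 °C → rt
Reagents that add atoms: iodoethane, CCI
Why: C-Alkylation of the potassium salt of the phosphonoacetate with iodoethane supplies the α-ethyl Still–Gennari reagent.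

Step 19
Reactants: 25 (2R,4E)-5-iodo-2-methylpent-4-enal; 27 methyl 2-[bis(2,2,2-trifluoroethoxy)phosphoryl]butanoate
Product: 28 methyl (2Z,4R,6E)-2-ethyl-7-iodo-4-methylhepta-2,6-dienoate
Conditions: KN(SiMe3)2, 18-crown-6, THF, −78 °C
Reagents that add atoms: none
Why: Still–Gennari olefination: the bis(trifluoroethyl) phosphonate anion with a crown-sequestered potassium ion adds irreversibly and eliminates fast, so the kinetic Z trisubstituted enoate (C8=C9) is formed.

Step 20
Reactants: 28 methyl (2Z,4R,6E)-2-ethyl-7-iodo-4-methylhepta-2,6-dienoate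
Product: 29 (2Z,4R,6E)-2-ethyl-7-iodo-4-methylhepta-2,6-dien-1-ol
Conditions: i-Bu2AlH, CH2Cl2, −78 °C
Reagents that add atoms: none
Why: i-Bu2AlH reduces the enoate 1,2 to the allylic alcohol at low temperature without touching the alkenyl iodide or the Z double bond.

Step 21
Reactants: 29 (2Z,4R,6E)-2-ethyl-7-iodo-4-methylhepta-2,6-dien-1-ol
Product: 31 (2E,4Z,6R,8E)-4-ethyl-9-iodo-N-methoxy-N,6-dimethylnona-2,4,8-trienamide, via Z-enal 30 (not isolated)
Conditions: MnO2 (excess), Ph3P=CHC(O)N(OMe)Me, CH2Cl2, rt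
Reagents that add atoms: N-methoxy-N-methyl-2-(triphenyl-λ5-phosphanylidene)acetamide, CON(C)C(=O)C=P(c1ccccc1)(c1ccccc1)c1ccccc1
Why: Tandem oxidation–Wittig reaction: MnO2 oxidises the allylic alcohol and the amide-stabilised ylide traps the isomerisation-prone Z-enal as it forms, building the C6=C7 bond with E geometry.

Step 22
Reactants: 31 (2E,4Z,6R,8E)-4-ethyl-9-iodo-N-methoxy-N,6-dimethylnona-2,4,8-trienamide
Product: 32 (2E,4Z,6R,8E)-4-ethyl-9-iodo-6-methylnona-2,4,8-trienal
Conditions: i-Bu2AlH, THF, −78 °C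
Reagents that add atoms: none
Why: Weinreb amide reduction: the chelated tetrahedral aluminium adduct survives until work-up, so the aldehyde is obtained without over-reduction.

Step 23
Reactants: 32 (2E,4Z,6R,8E)-4-ethyl-9-iodo-6-methylnona-2,4,8-trienal
Product: 33 (3S,4R,5E,7Z,9R,11E)-7-ethyl-12-iodo-3,9-dimethyldodeca-1,5,7,11-tetraen-4-ol
Conditions: trans-but-2-ene, KOt-Bu, n-BuLi, THF, −78 → −45 °C; (−)-Ipc2BOMe, −78 °C; BF3·OEt2; 32, −78 °C; then NaOH, H2O2
Reagents that add atoms: trans-but-2-ene, C/C=C/C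
Why: Brown crotylboration as in step 4: the chair transition state gives the anti C4/C5 pair and the same isopinocampheyl groups direct 1,2-addition to the si face of the dienal, setting C5 (R) and C4 (S) under reagent control.

Step 24
Reactants: 33 (3S,4R,5E,7Z,9R,11E)-7-ethyl-12-iodo-3,9-dimethyldodeca-1,5,7,11-tetraen-4-ol
Product: 34 (3S,4R,5E,7Z,9R,11E)-7-ethyl-12-iodo-3,9-dimethyldodeca-1,5,7,11-tetraen-4-yl prop-2-enoate
Conditions: acryloyl chloride, i-Pr2NEt, CH2Cl2, −78 → 0 °C
Reagents that add atoms: prop-2-enoyl chloride, C=CC(=O)Cl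
Why: O-Acylation of the secondary allylic alcohol with acryloyl chloride under amine base gives the diene ester needed for ring closure.

Step 25
Reactants: 34 (3S,4R,5E,7Z,9R,11E)-7-ethyl-12-iodo-3,9-dimethyldodeca-1,5,7,11-tetraen-4-yl prop-2-enoate
Product: 35 (5S,6R)-6-[(1E,3Z,5R,7E)-3-ethyl-8-iodo-5-methylocta-1,3,7-trien-1-yl]-5-methyl-5,6-dihydro-2H-pyran-2-one
Conditions: second-generation Grubbs catalyst (5 mol %), CH2Cl2 (high dilution), 40 °C
Reagents that add atoms: none
Why: Ring-closing metathesis: the ruthenium carbene forms at the terminal vinyl group and closes onto the acrylate to give the six-membered lactone (ring atoms O, C1–C5) with loss of ethene, the internal diene and the iodoalkene being much less reactive.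

**Union and finish**

Step 26
Reactants: 35 (5S,6R)-6-[(1E,3Z,5R,7E)-3-ethyl-8-iodo-5-methylocta-1,3,7-trien-1-yl]-5-methyl-5,6-dihydro-2H-pyran-2-one; 22 (2S,3R,4R,5E)-2-[(2R,3R,5R)-5-(2-hydroxyethyl)-3,5-dimethyloxolan-2-yl]-4-methyl-6-(tributylstannyl)hept-5-en-3-ol
Product: 36 (5S,6R)-6-[(1E,3Z,5R,7E,9E,11R,12R,13S)-3-ethyl-12-hydroxy-13-[(2R,3R,5R)-5-(2-hydroxyethyl)-3,5-dimethyloxolan-2-yl]-5,9,11-trimethyltetradeca-1,3,7,9-tetraen-1-yl]-5-methyl-5,6-dihydro-2H-pyran-2-one
Conditions: Pd(PPh3)4 (10 mol %), copper thiophene-2-carboxylate CuO2CC4H3S (1.5 equiv), Bu4N[O2PPh2] (1.5 equiv), DMF, rt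
Reagents that add atoms: none
Why: Stille cross-coupling with copper-assisted tin transfer joins C13 to C14 with retention at both alkenes under neutral conditions that tolerate the lactone and the free hydroxyls.

Step 27
Reactants: 36 the C17,C24-diol named in step 26
Product: 37 (5S,6R)-6-[(1E,3Z,5R,7E,9E,11R,13R)-3-ethyl-5,9,11-trimethyl-13-[(2R,3R,5R)-3,5-dimethyl-5-(2-oxoethyl)oxolan-2-yl]-12-oxotetradeca-1,3,7,9-tetraen-1-yl]-5-methyl-5,6-dihydro-2H-pyran-2-one (CNP0166598.2)
Conditions: Dess–Martin periodinane (3 equiv), NaHCO3, CH2Cl2, 0 °C → rt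
Reagents that add atoms: none
Why: Dess–Martin oxidation converts the C17 carbinol into the ketone and the C24 alcohol into the aldehyde in one operation, the bicarbonate buffer guarding C16 and C18 against epimerisation.

**Compound list**

1 | (4S)-4-benzyl-3-propanoyl-1,3-oxazolidin-2-one | CCC(=O)N1[C@@H](Cc2ccccc2)COC1=O | starting material
2 | 3-bromoprop-1-yne | C#CCBr | starting material
3 | (4S)-4-benzyl-3-[(2R)-2-methylpent-4-ynoyl]-1,3-oxazolidin-2-one | C#CC[C@@H](C)C(=O)N1[C@@H](Cc2ccccc2)COC1=O | intermediate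
4 | (2R)-2-methylpent-4-yn-1-ol | C#CC[C@@H](C)CO | intermediate
5 | (2R)-2-methylpent-4-ynal | C#CC[C@@H](C)C=O | intermediate
6 | (3S,4R,5R)-3,5-dimethyloct-1-en-7-yn-4-ol | C=C[C@H](C)[C@H](O)[C@H](C)CC#C | intermediate
7 | 3-[(2R,3R,4R)-3-hydroxy-4-methylhept-6-yn-2-yl]-1,2,4-trioxolane (ozonide, mixture at the ring carbon) | C1OOC(O1)[C@H](C)[C@H](O)[C@H](C)CC#C | intermediate (not isolated)
8 | (2S,3R,4R)-2,4-dimethylhept-6-yne-1,3-diol | OC[C@H](C)[C@H](O)[C@H](C)CC#C | intermediate
9 | (2S,3R,4R)-1-{[tert-butyl(dimethyl)silyl]oxy}-2,4-dimethylhept-6-yn-3-ol | CC(C)(C)[Si](C)(C)OC[C@H](C)[C@H](O)[C@H](C)CC#C | intermediate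
10 | (E)-alkenyl(dimethyl)alane from 9, C23–AlMe2 with the C19 oxygen as O–AlMe2 | CC(C)(C)[Si](C)(C)OC[C@H](C)[C@H](O[Al](C)C)[C@H](C)C/C(C)=C/[Al](C)C | intermediate (not isolated)
11 | (2E,5R,6R,7S)-8-{[tert-butyl(dimethyl)silyl]oxy}-3,5,7-trimethyloct-2-ene-1,6-diol | CC(C)(C)[Si](C)(C)OC[C@H](C)[C@H](O)[C@H](C)C/C(C)=C/CO | intermediate
12 | (2E,5R,6R,7S)-8-{[tert-butyl(dimethyl)silyl]oxy}-6-hydroxy-3,5,7-trimethyloct-2-en-1-yl methyl carbonate | CC(C)(C)[Si](C)(C)OC[C@H](C)[C@H](O)[C@H](C)C/C(C)=C/COC(=O)OC | intermediate (key-step precursor)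
13 | tert-butyl{(2S)-2-[(2R,3R,5R)-5-ethenyl-3,5-dimethyloxolan-2-yl]propoxy}dimethylsilane | CC(C)(C)[Si](C)(C)OC[C@H](C)[C@@H]1O[C@@](C)(C=C)C[C@H]1C | intermediate (key-step product)
14 | (2S)-2-[(2R,3R,5R)-5-ethenyl-3,5-dimethyloxolan-2-yl]propan-1-ol | OC[C@H](C)[C@@H]1O[C@@](C)(C=C)C[C@H]1C | intermediate
15 | (2R)-2-[(2R,3R,5R)-5-ethenyl-3,5-dimethyloxolan-2-yl]propanal | O=C[C@H](C)[C@@H]1O[C@@](C)(C=C)C[C@H]1C | intermediate
16 | (2S)-pent-3-yn-2-ol | C[C@H](O)C#CC | starting material
17 | (2S)-pent-3-yn-2-yl methanesulfonate | C[C@H](OS(C)(=O)=O)C#CC | intermediate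
18 | ethyl[(aR)-penta-2,3-dien-2-yl]zinc | CC[Zn]C(C)=[C@@]=C(C)[H] | intermediate (not isolated)
19 | (2S,3R,4R)-2-[(2R,3R,5R)-5-ethenyl-3,5-dimethyloxolan-2-yl]-4-methylhept-5-yn-3-ol | CC#C[C@@H](C)[C@@H](O)[C@H](C)[C@@H]1O[C@@](C)(C=C)C[C@H]1C | intermediate
20 | (2S,3R,4R,5E)-2-[(2R,3R,5R)-5-ethenyl-3,5-dimethyloxolan-2-yl]-4-methyl-6-(tributylstannyl)hept-5-en-3-ol | CCCC[Sn](CCCC)(CCCC)/C(C)=C/[C@@H](C)[C@@H](O)[C@H](C)[C@@H]1O[C@@](C)(C=C)C[C@H]1C | intermediate
21 | C24 B-alkyl-9-borabicyclo[3.3.1]nonane adduct of 20 | CCCC[Sn](CCCC)(CCCC)/C(C)=C/[C@@H](C)[C@@H](O)[C@H](C)[C@@H]1O[C@@](C)(CCB2C3CCCC2CCC3)C[C@H]1C | intermediate (not isolated)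
22 | (2S,3R,4R,5E)-2-[(2R,3R,5R)-5-(2-hydroxyethyl)-3,5-dimethyloxolan-2-yl]-4-methyl-6-(tributylstannyl)hept-5-en-3-ol | CCCC[Sn](CCCC)(CCCC)/C(C)=C/[C@@H](C)[C@@H](O)[C@H](C)[C@@H]1O[C@@](C)(CCO)C[C@H]1C | intermediate (East half)
23 | (E)-alkenylzirconocene chloride of the zirconium alkoxide of 4 (cyclopentadienyl rings drawn σ-bonded) | Cl[Zr](C1C=CC=C1)(C1C=CC=C1)/C=C/C[C@@H](C)CO[Zr](Cl)(C1C=CC=C1)C1C=CC=C1 | intermediate (not isolated)
24 | (2R,4E)-5-iodo-2-methylpent-4-en-1-ol | OC[C@H](C)C/C=C/I | intermediate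
25 | (2R,4E)-5-iodo-2-methylpent-4-enal | O=C[C@H](C)C/C=C/I | intermediate
26 | methyl 2-[bis(2,2,2-trifluoroethoxy)phosphoryl]acetate | COC(=O)CP(=O)(OCC(F)(F)F)OCC(F)(F)F | starting material
27 | methyl 2-[bis(2,2,2-trifluoroethoxy)phosphoryl]butanoate (racemic) | CCC(C(=O)OC)P(=O)(OCC(F)(F)F)OCC(F)(F)F | intermediate
28 | methyl (2Z,4R,6E)-2-ethyl-7-iodo-4-methylhepta-2,6-dienoate | CC/C(C(=O)OC)=C/[C@H](C)C/C=C/I | intermediate
29 | (2Z,4R,6E)-2-ethyl-7-iodo-4-methylhepta-2,6-dien-1-ol | CC/C(CO)=C/[C@H](C)C/C=C/I | intermediate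
30 | (2Z,4R,6E)-2-ethyl-7-iodo-4-methylhepta-2,6-dienal | CC/C(C=O)=C/[C@H](C)C/C=C/I | intermediate (not isolated)
31 | (2E,4Z,6R,8E)-4-ethyl-9-iodo-N-methoxy-N,6-dimethylnona-2,4,8-trienamide | CC/C(/C=C/C(=O)N(C)OC)=C/[C@H](C)C/C=C/I | intermediate
32 | (2E,4Z,6R,8E)-4-ethyl-9-iodo-6-methylnona-2,4,8-trienal | CC/C(/C=C/C=O)=C/[C@H](C)C/C=C/I | intermediate
33 | (3S,4R,5E,7Z,9R,11E)-7-ethyl-12-iodo-3,9-dimethyldodeca-1,5,7,11-tetraen-4-ol | CCC(=C/[C@H](C)C/C=C/I)/C=C/[C@@H](O)[C@@H](C)C=C | intermediate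
34 | (3S,4R,5E,7Z,9R,11E)-7-ethyl-12-iodo-3,9-dimethyldodeca-1,5,7,11-tetraen-4-yl prop-2-enoate | CCC(=C/[C@H](C)C/C=C/I)/C=C/[C@@H](OC(=O)C=C)[C@@H](C)C=C | intermediate
35 | (5S,6R)-6-[(1E,3Z,5R,7E)-3-ethyl-8-iodo-5-methylocta-1,3,7-trien-1-yl]-5-methyl-5,6-dihydro-2H-pyran-2-one | CCC(=C/[C@H](C)C/C=C/I)/C=C/[C@H]1OC(=O)C=C[C@@H]1C | intermediate (West half)
36 | C17,C24-diol: (5S,6R)-6-[(1E,3Z,5R,7E,9E,11R,12R,13S)-3-ethyl-12-hydroxy-13-[(2R,3R,5R)-5-(2-hydroxyethyl)-3,5-dimethyloxolan-2-yl]-5,9,11-trimethyltetradeca-1,3,7,9-tetraen-1-yl]-5-methyl-5,6-dihydro-2H-pyran-2-one | CCC(=C/[C@H](C)C/C=C/C(C)=C/[C@@H](C)[C@@H](O)[C@H](C)[C@@H]1O[C@@](C)(CCO)C[C@H]1C)/C=C/[C@H]1OC(=O)C=C[C@@H]1C | intermediate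
37 | CNP0166598.2: (5S,6R)-6-[(1E,3Z,5R,7E,9E,11R,13R)-3-ethyl-5,9,11-trimethyl-13-[(2R,3R,5R)-3,5-dimethyl-5-(2-oxoethyl)oxolan-2-yl]-12-oxotetradeca-1,3,7,9-tetraen-1-yl]-5-methyl-5,6-dihydro-2H-pyran-2-one | CCC(=C/[C@H](C)C/C=C/C(C)=C/[C@@H](C)C(=O)[C@H](C)[C@@H]1O[C@@](C)(CC=O)C[C@H]1C)/C=C/[C@H]1OC(=O)C=C[C@@H]1C | target

Total step count: 27. Longest linear sequence: 16 steps from compound 1 (steps 1–11, 13–15, 26, 27); the West branch from 1 is 13 steps (1, 2, 16, 17, 19–27).

**Steps most likely to fail**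

1. Step 9. The ligand-controlled face selection at C22 may be opposed by the substrate, so that closure is slow or poorly face-selective, and the π-allyl complex may instead lose a proton to a diene. The first adjustment is the ligand antipode. The fallback sets C22 by a reagent-controlled epoxidation; it sets out from 11 and returns at 13. Sharpless asymmetric epoxidation of 11 (Ti(Oi-Pr)4, L-(+)-diethyl tartrate, t-BuOOH, 4 Å sieves, CH2Cl2, −20 °C) should give the (2S,3S)-epoxy alcohol F1. With catalytic camphorsulfonic acid the C19 hydroxyl opens the epoxide at the tertiary carbon C22 with inversion (5-exo) to give the oxolane diol F2, already (22R). Thiocarbonyldiimidazole converts the 1,2-diol into the cyclic thionocarbonate F3, and Corey–Winter elimination with P(OMe)3 at reflux gives the vinyl oxolane 13.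

2. Step 14. The hydropalladation may deliver tin partly to C15, and Bu3SnH may be consumed by dimerisation to the distannane. The fallback obtains regiocontrol by reversible hydrozirconation; it sets out from 19 and returns at 22. 9-BBN, which hydroborates a terminal alkene faster than an internal alkyne, followed by NaOH/H2O2 should give the alkynediol F4. Et3SiCl and imidazole give the bis(triethylsilyl) ether F5. Excess Cp2Zr(H)Cl at 50 °C places zirconium on the less hindered C14, and iodine gives the E alkenyl iodide F6. t-BuLi at −78 °C followed by Bu3SnCl gives the stannane F7, and Bu4NF removes both silyl groups to give 22.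

3. Step 26. Tin-to-palladium transfer from the α-methyl-substituted stannane may be slow, so that protodestannylation or homocoupling takes over. The fallback exchanges the roles of the partners; it sets out from 22 and 35 and returns at 36. Iodine converts 22 with retention into the alkenyl iodide F8. Compound 35 is stannylated with Me3SnSnMe3 and Pd(PPh3)4 to the unhindered E alkenylstannane F9. Coupling of F8 with F9 (Pd2(dba)3, AsPh3, N-methylpyrrolidone, rt) gives 36.

Further compounds
F1 | step 9 | [(2S,3S)-3-[(2R,3R,4S)-5-{[tert-butyl(dimethyl)silyl]oxy}-3-hydroxy-2,4-dimethylpentyl]-3-methyloxiran-2-yl]methanol | CC(C)(C)[Si](C)(C)OC[C@H](C)[C@H](O)[C@H](C)C[C@]1(C)O[C@H]1CO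
F2 | step 9 | oxolane diol, 13 with (1S)-CH(OH)CH2OH in place of the vinyl group | CC(C)(C)[Si](C)(C)OC[C@H](C)[C@@H]1O[C@@](C)([C@@H](O)CO)C[C@H]1C
F3 | step 9 | cyclic thionocarbonate (1,3-dioxolane-2-thione) of F2 | CC(C)(C)[Si](C)(C)OC[C@H](C)[C@@H]1O[C@@](C)([C@@H]2COC(=S)O2)C[C@H]1C
F4 | step 14 | (2S,3R,4R)-2-[(2R,3R,5R)-5-(2-hydroxyethyl)-3,5-dimethyloxolan-2-yl]-4-methylhept-5-yn-3-ol | CC#C[C@@H](C)[C@@H](O)[C@H](C)[C@@H]1O[C@@](C)(CCO)C[C@H]1C
F5 | step 14 | bis(triethylsilyl) ether of F4 | CC#C[C@@H](C)[C@@H](O[Si](CC)(CC)CC)[C@H](C)[C@@H]1O[C@@](C)(CCO[Si](CC)(CC)CC)C[C@H]1C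
F6 | step 14 | (E)-C14 alkenyl iodide, bis(triethylsilyl) ether | I/C(C)=C/[C@@H](C)[C@@H](O[Si](CC)(CC)CC)[C@H](C)[C@@H]1O[C@@](C)(CCO[Si](CC)(CC)CC)C[C@H]1C
F7 | step 14 | bis(triethylsilyl) ether of 22 | CCCC[Sn](CCCC)(CCCC)/C(C)=C/[C@@H](C)[C@@H](O[Si](CC)(CC)CC)[C@H](C)[C@@H]1O[C@@](C)(CCO[Si](CC)(CC)CC)C[C@H]1C
F8 | step 26 | (2S,3R,4R,5E)-2-[(2R,3R,5R)-5-(2-hydroxyethyl)-3,5-dimethyloxolan-2-yl]-6-iodo-4-methylhept-5-en-3-ol | I/C(C)=C/[C@@H](C)[C@@H](O)[C@H](C)[C@@H]1O[C@@](C)(CCO)C[C@H]1C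
F9 | step 26 | (5S,6R)-6-[(1E,3Z,5R,7E)-3-ethyl-5-methyl-8-(trimethylstannyl)octa-1,3,7-trien-1-yl]-5-methyl-5,6-dihydro-2H-pyran-2-one | CCC(=C/[C@H](C)C/C=C/[Sn](C)(C)C)/C=C/[C@H]1OC(=O)C=C[C@@H]1C
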